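**Strategy.** Ring A carries oxygen on C5, C6, C7 and C8. The fusion carbons C4a and C8a are therefore its only atoms without a hydroxy or methoxy group, and they are mapped onto the triple bond of mirror-symmetric 3,4,5,6-tetramethoxybenzyne. The route rests on cutting O1–C8a, C4–C4a and O1–C2 of ring C. In a single operation the aryne is released by fluoride from a hexasubstituted ortho-silylaryl triflate and takes up a dibenzyl-protected ring B arylpropiolic acid. The acyl group then moves from oxygen to carbon, and oxa-Michael addition closes the pyranone. Hydrogenolysis of the two benzyl ethers and cleavage of the 5-methyl ether, singled out by its peri carbonyl, then give gardenin E.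

Key step: step 9

Remark: flavone numbering is used (O1, C2, C3, C4, C4a, C5–C8, C8a for rings C and A, primed locants for ring B); the target has no stereocentre and no configured double bond, so no step has to control configuration.

Step 1
Reactants: 1 1,2,3,4-tetramethoxybenzene
Product: 4 2,3,4,5-tetramethoxyphenol, via aryllithium 2 (not isolated), via aryl boronate 3 (not isolated)
Conditions: n-BuLi, TMEDA, THF, 0 °C → rt; B(OMe)3, −78 °C → rt; AcOH, 30% H2O2, 0 °C → rt
Reagents that add atoms: hydrogen peroxide, OO
Why: Directed ortho-metalation at one of the two equivalent ring C–H positions next to a methoxy group, then borylation and peroxide oxidation of the C–B bond (lithiation–borylation–oxidation), should install the hydroxyl in one flask, and the mildly acidic oxidation spares the oxidisable phenol.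

Step 2
Reactants: 4 2,3,4,5-tetramethoxyphenol
Product: 5 2-bromo-3,4,5,6-tetramethoxyphenol
Conditions: NBS (1.0 equiv), MeCN, −20 → 0 °C, dark
Reagents that add atoms: N-bromosuccinimide, O=C1CCC(=O)N1Br
Why: Electrophilic aromatic bromination can occur only at the single remaining ring C–H, which is ortho to the free hydroxyl, and one equivalent of NBS in a dry, cold medium should hold back oxidation to a quinone.

Step 3
Reactants: 5 2-bromo-3,4,5,6-tetramethoxyphenol
Product: 8 3,4,5,6-tetramethoxy-2-(trimethylsilyl)phenyl trifluoromethanesulfonate, via silyl ether 6 (not isolated), via lithium phenoxide 7 (not isolated)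
Conditions: HMDS, THF, reflux, then evaporation; n-BuLi, THF, −100 → −80 °C; Tf2O, −100 °C → rt
Reagents that add atoms: hexamethyldisilazane, C[Si](C)(C)N[Si](C)(C)C; trifluoromethanesulfonic anhydride, O=S(=O)(OS(=O)(=O)C(F)(F)F)C(F)(F)F
Why: O-silylation, bromine–lithium exchange and migration of silicon from oxygen to the adjacent aryl carbanion (retro-Brook rearrangement) should give the ortho-silyl phenoxide, which Tf2O traps on oxygen, and this is the standard telescoped entry to ortho-silylaryl triflates.

Step 4
Reactants: 9 methyl 3,5-dihydroxy-4-methoxybenzoate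
Product: 10 methyl 3,5-bis(benzyloxy)-4-methoxybenzoate
Conditions: BnBr (2.3 equiv), K2CO3, DMF, 60 °C
Reagents that add atoms: benzyl bromide, BrCc1ccccc1
Why: Williamson ether synthesis on the two equivalent phenols gives benzyl ethers that tolerate hydride, MnO2, the phosphorus ylide, cold n-BuLi and hot fluoride, and that leave at the end under neutral hydrogenolysis.

Step 5
Reactants: 10 methyl 3,5-bis(benzyloxy)-4-methoxybenzoate
Product: 11 [3,5-bis(benzyloxy)-4-methoxyphenyl]methanol
Conditions: LiAlH4, THF, 0 °C → rt; aqueous work-up
Reagents that add atoms: none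
Why: Full hydride reduction of the aryl ester to the benzylic alcohol is preferred to a partial reduction because it can neither stall nor overshoot, and the ethers are inert to LiAlH4.

Step 6
Reactants: 11 [3,5-bis(benzyloxy)-4-methoxyphenyl]methanol
Product: 12 3,5-bis(benzyloxy)-4-methoxybenzaldehyde
Conditions: activated MnO2, CH2Cl2, rt
Reagents that add atoms: none
Why: Heterogeneous MnO2 oxidation is selective for benzylic alcohols and stops at the aldehyde.

Step 7
Reactants: 12 3,5-bis(benzyloxy)-4-methoxybenzaldehyde
Product: 13 1,3-bis(benzyloxy)-5-(2,2-dibromoethenyl)-2-methoxybenzene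
Conditions: CBr4 (2 equiv), PPh3 (4 equiv), CH2Cl2, 0 °C
Reagents that add atoms: carbon tetrabromide, BrC(Br)(Br)Br
Why: This is the first stage of the Corey–Fuchs homologation, a Wittig-type dibromo-olefination by Ph3P=CBr2 that works well on electron-rich, non-enolisable benzaldehydes.

Step 8
Reactants: 13 1,3-bis(benzyloxy)-5-(2,2-dibromoethenyl)-2-methoxybenzene
Product: 15 3-[3,5-bis(benzyloxy)-4-methoxyphenyl]prop-2-ynoic acid, via lithium acetylide 14 (not isolated)
Conditions: n-BuLi (2.2 equiv), THF, −78 → −20 °C; dry CO2, −78 °C → rt; 1 M HCl, 0 °C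
Reagents that add atoms: carbon dioxide, O=C=O
Why: In the second stage of the Corey–Fuchs sequence, bromine–lithium exchange, loss of LiBr with 1,2-shift (Fritsch–Buttenberg–Wiechell rearrangement) and deprotonation should give acetylide 14, whose carboxylation is a standard route to arylpropiolic acids, while the low temperature protects the benzyl ethers from benzylic metalation.

Step 9
Reactants: 8 3,4,5,6-tetramethoxy-2-(trimethylsilyl)phenyl trifluoromethanesulfonate; 15 3-[3,5-bis(benzyloxy)-4-methoxyphenyl]prop-2-ynoic acid
Product: 18 3',5'-bis(benzyloxy)-4',5,6,7,8-pentamethoxyflavone, via aryne 16 (not isolated), via ynone 17 (not isolated)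
Conditions: 8 (1.5 equiv), CsF (4 equiv), THF (0.02 M), sealed tube, 125 °C
Reagents that add atoms: none
Why: Fluoride removes the silyl group of 8 and triflate departs to give aryne 16, while CsF turns 15 into its caesium carboxylate and stores the proton as poorly soluble bifluoride. The carboxylate oxygen adds to one aryne carbon (O1–C8a) and the neighbouring aryl anion attacks its own ester carbonyl through a four-membered transition state, an anionic Fries-type O-to-C acyl shift that makes C4–C4a and frees the phenoxide of ynone 17. The closest known reaction type is the formal insertion of arynes into the C–O bond of carboxylic acids, which with 3-arylpropiolic acids is known to run on to flavones. Ring C, the only ring formed, closes by 6-endo-dig oxa-Michael addition of that phenoxide to the alkyne terminus (O1–C2) followed by protonation at C3, and in the aprotic medium a 5-exo-dig adduct can revert, so the more stable flavone should prevail over the aurone. No stereocentre arises and no regiochemical question exists, because a mirror plane bisects the triple bond of 16 and both of its carbons lead to the same product. The selectivity needed is acyl transfer over protonation of the aryl anion to the simple aryl ester, and it is secured by high dilution, high temperature and the lack of a soluble proton donor, with the ortho methoxy groups buttressing the ester carbonyl towards the carbanion.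

Step 10
Reactants: 18 3',5'-bis(benzyloxy)-4',5,6,7,8-pentamethoxyflavone
Product: 19 3',5'-dihydroxy-4',5,6,7,8-pentamethoxyflavone
Conditions: H2 (1 atm), 10% Pd/C, EtOAc–MeOH, rt
Reagents that add atoms: none
Why: Catalytic hydrogenolysis of aryl benzyl ethers leaves the flavone C2–C3 double bond and all methyl ethers untouched at one atmosphere, and it is placed first so that no acid ever meets a benzyl ether that could ionise and alkylate the electron-rich rings.

Step 11
Reactants: 19 3',5'-dihydroxy-4',5,6,7,8-pentamethoxyflavone
Product: 20 gardenin E (5,3',5'-trihydroxy-4',6,7,8-tetramethoxyflavone)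
Conditions: 3 M HCl, aqueous EtOH, reflux, N2
Reagents that add atoms: none
Why: Acid-promoted peri-selective O-demethylation, routine for 5,6,7,8-tetramethoxyflavones, should touch only the 5-methyl ether because protonation of the C4 carbonyl activates that oxygen alone for SN2 attack by chloride and the freed hydroxyl is locked in a hydrogen bond, while a Wessely–Moser ring opening and reclosure would be degenerate on this symmetric ring A.

**Compound list**

1 | 1,2,3,4-tetramethoxybenzene | COc1ccc(OC)c(OC)c1OC | starting material
2 | 2,3,4,5-tetramethoxyphenyllithium | [Li]c1cc(OC)c(OC)c(OC)c1OC | intermediate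
3 | dimethyl (2,3,4,5-tetramethoxyphenyl)boronate | COB(OC)c1cc(OC)c(OC)c(OC)c1OC | intermediate
4 | 2,3,4,5-tetramethoxyphenol | COc1cc(O)c(OC)c(OC)c1OC | intermediate
5 | 2-bromo-3,4,5,6-tetramethoxyphenol | COc1c(O)c(Br)c(OC)c(OC)c1OC | intermediate
6 | (2-bromo-3,4,5,6-tetramethoxyphenoxy)trimethylsilane | COc1c(O[Si](C)(C)C)c(Br)c(OC)c(OC)c1OC | intermediate
7 | lithium 3,4,5,6-tetramethoxy-2-(trimethylsilyl)phenoxide | [Li+].[O-]c1c(OC)c(OC)c(OC)c(OC)c1[Si](C)(C)C | intermediate
8 | 3,4,5,6-tetramethoxy-2-(trimethylsilyl)phenyl trifluoromethanesulfonate | COc1c(OC)c(OC)c(OC)c([Si](C)(C)C)c1OS(=O)(=O)C(F)(F)F | intermediate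
9 | methyl 3,5-dihydroxy-4-methoxybenzoate | COC(=O)c1cc(O)c(OC)c(O)c1 | starting material
10 | methyl 3,5-bis(benzyloxy)-4-methoxybenzoate | COC(=O)c1cc(OCc2ccccc2)c(OC)c(OCc2ccccc2)c1 | intermediate
11 | [3,5-bis(benzyloxy)-4-methoxyphenyl]methanol | COc1c(OCc2ccccc2)cc(CO)cc1OCc1ccccc1 | intermediate
12 | 3,5-bis(benzyloxy)-4-methoxybenzaldehyde | COc1c(OCc2ccccc2)cc(C=O)cc1OCc1ccccc1 | intermediate
13 | 1,3-bis(benzyloxy)-5-(2,2-dibromoethenyl)-2-methoxybenzene | COc1c(OCc2ccccc2)cc(C=C(Br)Br)cc1OCc1ccccc1 | intermediate
14 | lithium [3,5-bis(benzyloxy)-4-methoxyphenyl]acetylide | COc1c(OCc2ccccc2)cc(C#C[Li])cc1OCc1ccccc1 | intermediate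
15 | 3-[3,5-bis(benzyloxy)-4-methoxyphenyl]prop-2-ynoic acid | COc1c(OCc2ccccc2)cc(C#CC(=O)O)cc1OCc1ccccc1 | intermediate
16 | 3,4,5,6-tetramethoxybenzyne | COC1=C(OC)C(OC)=C(OC)C#C1 | intermediate
17 | 3-[3,5-bis(benzyloxy)-4-methoxyphenyl]-1-(2-hydroxy-3,4,5,6-tetramethoxyphenyl)prop-2-yn-1-one (present as its caesium phenoxide) | COc1c(OCc2ccccc2)cc(C#CC(=O)c2c(O)c(OC)c(OC)c(OC)c2OC)cc1OCc1ccccc1 | intermediate
18 | 3',5'-bis(benzyloxy)-4',5,6,7,8-pentamethoxyflavone | COc1c(OCc2ccccc2)cc(-c2cc(=O)c3c(OC)c(OC)c(OC)c(OC)c3o2)cc1OCc1ccccc1 | intermediate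
19 | 3',5'-dihydroxy-4',5,6,7,8-pentamethoxyflavone | COc1c(O)cc(-c2cc(=O)c3c(OC)c(OC)c(OC)c(OC)c3o2)cc1O | intermediate
20 | gardenin E | COc1c(O)cc(-c2cc(=O)c3c(O)c(OC)c(OC)c(OC)c3o2)cc1O | target

**Step count.** Total: 11 steps (3 to the aryne precursor, 5 to the acid, the key step, 2 afterwards). Longest linear sequence: 8 steps (9 → 20, steps 4–11).

**Steps most likely to fail**

Step 9. The aryl anion may be protonated before it reaches the ester carbonyl, which would stop the sequence at simple O-arylation. The propiolate may lose CO2 at 125 °C. The crowded aryne may also be consumed by side reactions faster than by the weakly nucleophilic carboxylate. The fallback builds ring C in the classical way without an aryne and sets out from 4 and 12. Ortho C-acetylation of 4 at its only free position (Ac2O, BF3·OEt2, 70 °C) should give 1-(2-hydroxy-3,4,5,6-tetramethoxyphenyl)ethan-1-one F1. Claisen–Schmidt condensation of this ketone with 12 (KOH, EtOH, rt) should give (E)-3-[3,5-bis(benzyloxy)-4-methoxyphenyl]-1-(2-hydroxy-3,4,5,6-tetramethoxyphenyl)prop-2-en-1-one F2. Oxidative cyclisation of the 2'-hydroxychalcone (catalytic I2, DMSO, 120 °C) comes back to the route at 18.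

Step 3. On the hexasubstituted ring the aryllithium may be quenched by protonation before silicon migrates. The crowded phenoxide may be sulfonylated sluggishly. The electron-rich aryl silane may also protodesilylate during work-up. The fallback replaces halogen–metal exchange and silyl migration by directed ortho-metalation of a carbamate. It sets out from 4 and makes step 2 unnecessary. Carbamoylation (ClC(O)NEt2, NaH, THF) should give 2,3,4,5-tetramethoxyphenyl N,N-diethylcarbamate F3. Lithiation at the only ring C–H, flanked by carbamate and methoxy (s-BuLi, TMEDA, THF, −78 °C), and a TMSCl quench should give 3,4,5,6-tetramethoxy-2-(trimethylsilyl)phenyl N,N-diethylcarbamate F4. Reductive removal of the carbamate (LiAlH4, THF, reflux) should give 3,4,5,6-tetramethoxy-2-(trimethylsilyl)phenol F5. Triflation under basic conditions (NaH, PhNTf2, THF) comes back to the route at 8.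

Step 11. The ether cleavage may be slow or incomplete. Prolonged heating may also remove a second methyl group, either at O6 next to the freed hydroxyl or at O7. The fallback swaps the order of the endgame and replaces Brønsted activation by a metal chelate. It sets out from 18. AlCl3 attenuated by MeCN (60 °C, then dilute HCl) binds the C4 carbonyl and the peri oxygen in a six-membered chelate and spares benzyl ethers, which should give 3',5'-bis(benzyloxy)-5-hydroxy-4',6,7,8-tetramethoxyflavone F6. Hydrogenolysis (H2, Pd/C, EtOAc–MeOH) then comes back to the route at 20.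

**Further compounds**

F1 | step 9 | 1-(2-hydroxy-3,4,5,6-tetramethoxyphenyl)ethan-1-one | CC(=O)c1c(O)c(OC)c(OC)c(OC)c1OC
F2 | step 9 | (E)-3-[3,5-bis(benzyloxy)-4-methoxyphenyl]-1-(2-hydroxy-3,4,5,6-tetramethoxyphenyl)prop-2-en-1-one | COc1c(OCc2ccccc2)cc(/C=C/C(=O)c2c(O)c(OC)c(OC)c(OC)c2OC)cc1OCc1ccccc1
F3 | step 3 | 2,3,4,5-tetramethoxyphenyl N,N-diethylcarbamate | CCN(CC)C(=O)Oc1cc(OC)c(OC)c(OC)c1OC
F4 | step 3 | 3,4,5,6-tetramethoxy-2-(trimethylsilyl)phenyl N,N-diethylcarbamate | CCN(CC)C(=O)Oc1c([Si](C)(C)C)c(OC)c(OC)c(OC)c1OC
F5 | step 3 | 3,4,5,6-tetramethoxy-2-(trimethylsilyl)phenol | Oc1c([Si](C)(C)C)c(OC)c(OC)c(OC)c1OC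
F6 | step 11 | 3',5'-bis(benzyloxy)-5-hydroxy-4',6,7,8-tetramethoxyflavone | COc1c(OCc2ccccc2)cc(-c2cc(=O)c3c(O)c(OC)c(OC)c(OC)c3o2)cc1OCc1ccccc1
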